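**Plan**

- Retrosynthesis: the two peri O-methyl groups and a Boc group are put back first. Ring C of the flavanone is then cut at O1–C8a and C4–C4a, which takes ring A off as 3,5-dimethoxybenzyne and leaves the four-membered (S)-β-lactone O1–C2–C3–C4. The lactone is cut to an aryl aldehyde plus ketene, and the 3′–8″ biaryl bond is cut last (Suzuki–Miyaura).
- Forward: apigenin trimethyl ether is iodinated and borylated at C8″, coupled to the ring-B aldehyde, Boc-protected and converted into the β-lactone. The aryne then inserts into the lactone acyl–oxygen bond, so ring C grows from four to six atoms while ring A is fused on. BCl3 ends the route.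
- Enabling feature: in ring C the ether oxygen O1 and the ketone carbon C4 sit on the adjacent ring-A carbons C8a and C4a. This ortho oxy/acyl pattern is what an aryne leaves when it inserts into a C(=O)–O bond, and the oxygen on C5, next to C4a, is the 3-alkoxy group that directs such an aryne.
- Stereochemistry: the only stereocentre, C2 (S), is made as C4 of the lactone by alkaloid-catalysed ketene–aldehyde cycloaddition. No bond to it is broken afterwards, and the end game is acidic only, which avoids base-induced opening of the flavanone.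

Key step: step 8

Assumption: O-trimethylsilylquinidine is taken to give the (S)-lactone from aryl aldehydes and the quinine analogue its mirror image; if the sense proves opposite, the pseudoenantiomeric catalyst is used with no other change.

**Route**

Step 1
Reactants: 1 5,7-dimethoxy-2-(4-methoxyphenyl)-4H-chromen-4-one
Product: 2 8-iodo-5,7-dimethoxy-2-(4-methoxyphenyl)-4H-chromen-4-one
Conditions: I2, AgO2CCF3, CH2Cl2, rt, dark
Reagents that add atoms: iodine, II
Why: Electrophilic aromatic iodination by the iodonium equivalent formed from I2 and the silver salt; in 5-O-alkylated 5,7-dioxygenated flavones ring A is the most electron-rich ring and C8 is its reactive position, C6 being flanked by two methoxy groups.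

Step 2
Reactants: 2 8-iodo-5,7-dimethoxy-2-(4-methoxyphenyl)-4H-chromen-4-one
Product: 3 5,7-dimethoxy-2-(4-methoxyphenyl)-8-(4,4,5,5-tetramethyl-1,3,2-dioxaborolan-2-yl)-4H-chromen-4-one
Conditions: pinacolborane, PdCl2(MeCN)2 (3 mol %), SPhos, Et3N, 1,4-dioxane, 80 °C
Reagents that add atoms: pinacolborane, CC1(C)OBOC1(C)C
Why: Palladium-catalysed borylation of an aryl iodide with pinacolborane (Miyaura-type borylation), in which the amine base and the bulky biarylphosphine should cope with the doubly ortho-substituted, electron-rich iodide.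

Step 3
Reactants: 3 5,7-dimethoxy-2-(4-methoxyphenyl)-8-(4,4,5,5-tetramethyl-1,3,2-dioxaborolan-2-yl)-4H-chromen-4-one; 4 4-hydroxy-3-iodobenzaldehyde
Product: 5 3-[5,7-dimethoxy-2-(4-methoxyphenyl)-4-oxo-4H-chromen-8-yl]-4-hydroxybenzaldehyde
Conditions: Pd(OAc)2 (5 mol %), SPhos, K3PO4, 1,4-dioxane/H2O, 80 °C
Reagents that add atoms: none
Why: Suzuki–Miyaura coupling, for which SPhos-ligated palladium is the standard answer to tri-ortho-substituted biaryls and which tolerates the free phenol (as phenoxide) and the aldehyde.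

Step 4
Reactants: 5 3-[5,7-dimethoxy-2-(4-methoxyphenyl)-4-oxo-4H-chromen-8-yl]-4-hydroxybenzaldehyde
Product: 6 tert-butyl {2-[5,7-dimethoxy-2-(4-methoxyphenyl)-4-oxo-4H-chromen-8-yl]-4-formylphenyl} carbonate
Conditions: Boc2O, DMAP (cat.), Et3N, CH2Cl2, 0 °C to rt
Reagents that add atoms: di-tert-butyl dicarbonate, CC(C)(C)OC(=O)OC(=O)OC(C)(C)C
Why: DMAP-catalysed O-acylation of the phenol, which masks it against the aryne and turns the para oxygen from a donor into a weak acceptor, so that the later 4-aryl β-lactone should not ionise at its benzylic C–O bond.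

Step 5
Reactants: 6 tert-butyl {2-[5,7-dimethoxy-2-(4-methoxyphenyl)-4-oxo-4H-chromen-8-yl]-4-formylphenyl} carbonate
Product: 7 tert-butyl {2-[5,7-dimethoxy-2-(4-methoxyphenyl)-4-oxo-4H-chromen-8-yl]-4-[(2S)-4-oxooxetan-2-yl]phenyl} carbonate
Conditions: AcCl, iPr2NEt, O-trimethylsilylquinidine (10 mol %), LiClO4, CH2Cl2/Et2O, −78 °C
Reagents that add atoms: acetyl chloride, CC(Cl)=O
Why: Catalytic asymmetric ketene–aldehyde [2+2] cycloaddition under alkaloid/Lewis-acid co-catalysis, in which ketene made in situ gives a chiral ammonium enolate that adds through a LiClO4-organised closed transition state to one face of the aldehyde, and ring closure with loss of the catalyst sets the lactone carbinol centre as S.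

Step 6
Reactants: 8 3,5-dimethoxyphenol
Product: 9 2-bromo-3,5-dimethoxyphenol
Conditions: NBS, CH2Cl2, −78 °C
Reagents that add atoms: N-bromosuccinimide, O=C1CCC(=O)N1Br
Why: Electrophilic aromatic bromination ortho to the free hydroxyl (positions 2 and 6 are equivalent), with any 4-bromo isomer to be removed by chromatography.

Step 7
Reactants: 9 2-bromo-3,5-dimethoxyphenol
Product: 13 3,5-dimethoxy-2-(trimethylsilyl)phenyl trifluoromethanesulfonate, via trimethylsilyl ether 10 (not isolated), via aryllithium 11 (not isolated), via lithium silylphenoxide 12 (not isolated)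
Conditions: HMDS, THF, 65 °C, evaporation; n-BuLi, THF, −100 °C; Tf2O, −100 to −78 °C
Reagents that add atoms: hexamethyldisilazane, C[Si](C)(C)N[Si](C)(C)C; trifluoromethanesulfonic anhydride, O=S(=O)(OS(=O)(=O)C(F)(F)F)C(F)(F)F
Why: O-silylation, bromine–lithium exchange and 1,3 O-to-C silyl shift (retro-Brook rearrangement) followed by triflation of the phenoxide, the standard sequence to ortho-silylaryl triflates.

Step 8
Reactants: 7 tert-butyl {2-[5,7-dimethoxy-2-(4-methoxyphenyl)-4-oxo-4H-chromen-8-yl]-4-[(2S)-4-oxooxetan-2-yl]phenyl} carbonate; 13 3,5-dimethoxy-2-(trimethylsilyl)phenyl trifluoromethanesulfonate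
Product: 17 tert-butyl {2-[5,7-dimethoxy-2-(4-methoxyphenyl)-4-oxo-4H-chromen-8-yl]-4-[(2S)-5,7-dimethoxy-4-oxo-3,4-dihydro-2H-chromen-2-yl]phenyl} carbonate, via 3,5-dimethoxybenzyne 14 (not isolated), via alkoxide acyl fluoride 15 (not isolated), via aryl anion 16 (not isolated)
Conditions: 13 (1.5 equiv, slow addition), KF, 18-crown-6, THF, 0 °C to rt
Reagents that add atoms: none
Why: Proposed new method: fluoride, needed anyway to unmask aryne 14 from 13, is expected to act as an acyl-transfer relay: it attacks the strained lactone carbonyl of 7 (acyl–oxygen cleavage) to give alkoxide acyl fluoride 15, the alkoxide oxygen adds to the aryne, and the ortho aryl anion 16 so formed attacks the acyl fluoride and returns fluoride. A second channel, in which fluoride adds to the aryne first, the 2-fluoroaryl anion is acylated by the lactone and the released alkoxide closes by SNAr ortho to the new ketone, would converge on the same product. The closest known reaction types are the aryne insertion into the N–C(=O) bond of N-H β-lactams (four- to six-membered ring expansion to 2,3-dihydroquinolin-4-ones), the aryne C–O insertion of carboxylic acids giving ortho-hydroxyaryl ketones and chromanones, and the annulation of salicylates with arynes to xanthones, in each of which a heteroatom adds to the aryne and the aryl anion is then acylated intramolecularly. The ring closed is ring C, by nucleophilic addition of O1 to the aryne (O1–C8a) and 6-exo-trig acyl substitution (C4–C4a), so the four lactone atoms O1, C2, C3 and C4 are kept and C8a and C4a are inserted between O1 and C4. No stereocentre is created: C2 is carried over from the lactone carbinol carbon, no bond to it is broken, and the aprotic medium offers the aryl anion no proton source before acylation. The step needs regioselectivity, secured by the methoxy group next to the aryne bond, which sends the oxygen nucleophile to the distal carbon (future C8a) and leaves the anion ortho to methoxy (future C4a) as is general for 3-alkoxyarynes; it also needs acyl over benzylic C–O cleavage, secured by the hard fluoride and by the electron-poor Boc-oxy group para to C2.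

Step 9
Reactants: 17 tert-butyl {2-[5,7-dimethoxy-2-(4-methoxyphenyl)-4-oxo-4H-chromen-8-yl]-4-[(2S)-5,7-dimethoxy-4-oxo-3,4-dihydro-2H-chromen-2-yl]phenyl} carbonate
Product: 18 (2S)-5-hydroxy-2-{4-hydroxy-3-[5-hydroxy-7-methoxy-2-(4-methoxyphenyl)-4-oxo-4H-chromen-8-yl]phenyl}-7-methoxy-2,3-dihydro-4H-chromen-4-one
Conditions: BCl3, CH2Cl2, −78 to 0 °C; aqueous work-up
Reagents that add atoms: none
Why: Chelation-directed Lewis-acid ether cleavage, in which BCl3 bound to each carbonyl should remove only the two peri methoxy groups (C5 and C5″) while the tert-butyl carbonate is lost as tert-butyl chloride and CO2, and the base-free medium should not open the flavanone, so C2 stays S.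

**Compound list**

1 | 5,7-dimethoxy-2-(4-methoxyphenyl)-4H-chromen-4-one (apigenin trimethyl ether) | COc1ccc(-c2cc(=O)c3c(OC)cc(OC)cc3o2)cc1 | starting material
2 | 8-iodo-5,7-dimethoxy-2-(4-methoxyphenyl)-4H-chromen-4-one | COc1ccc(-c2cc(=O)c3c(OC)cc(OC)c(I)c3o2)cc1 | intermediate
3 | 5,7-dimethoxy-2-(4-methoxyphenyl)-8-(4,4,5,5-tetramethyl-1,3,2-dioxaborolan-2-yl)-4H-chromen-4-one | COc1ccc(-c2cc(=O)c3c(OC)cc(OC)c(B4OC(C)(C)C(C)(C)O4)c3o2)cc1 | intermediate
4 | 4-hydroxy-3-iodobenzaldehyde | O=Cc1ccc(O)c(I)c1 | starting material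
5 | 3-[5,7-dimethoxy-2-(4-methoxyphenyl)-4-oxo-4H-chromen-8-yl]-4-hydroxybenzaldehyde | COc1ccc(-c2cc(=O)c3c(OC)cc(OC)c(-c4cc(C=O)ccc4O)c3o2)cc1 | intermediate
6 | tert-butyl {2-[5,7-dimethoxy-2-(4-methoxyphenyl)-4-oxo-4H-chromen-8-yl]-4-formylphenyl} carbonate | COc1ccc(-c2cc(=O)c3c(OC)cc(OC)c(-c4cc(C=O)ccc4OC(=O)OC(C)(C)C)c3o2)cc1 | intermediate
7 | tert-butyl {2-[5,7-dimethoxy-2-(4-methoxyphenyl)-4-oxo-4H-chromen-8-yl]-4-[(2S)-4-oxooxetan-2-yl]phenyl} carbonate (the (4S)-4-aryl-oxetan-2-one) | COc1ccc(-c2cc(=O)c3c(OC)cc(OC)c(-c4cc([C@@H]5CC(=O)O5)ccc4OC(=O)OC(C)(C)C)c3o2)cc1 | intermediate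
8 | 3,5-dimethoxyphenol | COc1cc(O)cc(OC)c1 | starting material
9 | 2-bromo-3,5-dimethoxyphenol | COc1cc(O)c(Br)c(OC)c1 | intermediate
10 | (2-bromo-3,5-dimethoxyphenoxy)trimethylsilane | COc1cc(O[Si](C)(C)C)c(Br)c(OC)c1 | intermediate (not isolated)
11 | [2,4-dimethoxy-6-(trimethylsilyloxy)phenyl]lithium | COc1cc(O[Si](C)(C)C)c([Li])c(OC)c1 | intermediate (not isolated)
12 | lithium 3,5-dimethoxy-2-(trimethylsilyl)phenolate | COc1cc([O-])c([Si](C)(C)C)c(OC)c1.[Li+] | intermediate (not isolated)
13 | 3,5-dimethoxy-2-(trimethylsilyl)phenyl trifluoromethanesulfonate | COc1cc(OS(=O)(=O)C(F)(F)F)c([Si](C)(C)C)c(OC)c1 | intermediate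
14 | 3,5-dimethoxybenzyne (1,2-didehydro-3,5-dimethoxybenzene) | COC1=CC(OC)=CC#C1 | intermediate (not isolated)
15 | potassium (1S)-1-{4-[(tert-butoxycarbonyl)oxy]-3-[5,7-dimethoxy-2-(4-methoxyphenyl)-4-oxo-4H-chromen-8-yl]phenyl}-3-fluoro-3-oxopropan-1-olate | COc1ccc(-c2cc(=O)c3c(OC)cc(OC)c(-c4cc([C@@H]([O-])CC(F)=O)ccc4OC(=O)OC(C)(C)C)c3o2)cc1.[K+] | intermediate (not isolated)
16 | potassium 2-[(1S)-1-{4-[(tert-butoxycarbonyl)oxy]-3-[5,7-dimethoxy-2-(4-methoxyphenyl)-4-oxo-4H-chromen-8-yl]phenyl}-3-fluoro-3-oxopropoxy]-4,6-dimethoxybenzen-1-ide | COc1ccc(-c2cc(=O)c3c(OC)cc(OC)c(-c4cc([C@@H](Oc5cc(OC)cc(OC)[c-]5)CC(F)=O)ccc4OC(=O)OC(C)(C)C)c3o2)cc1.[K+] | intermediate (not isolated)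
17 | tert-butyl {2-[5,7-dimethoxy-2-(4-methoxyphenyl)-4-oxo-4H-chromen-8-yl]-4-[(2S)-5,7-dimethoxy-4-oxo-3,4-dihydro-2H-chromen-2-yl]phenyl} carbonate | COc1ccc(-c2cc(=O)c3c(OC)cc(OC)c(-c4cc([C@@H]5CC(=O)c6c(OC)cc(OC)cc6O5)ccc4OC(=O)OC(C)(C)C)c3o2)cc1 | intermediate
18 | (2S)-5-hydroxy-2-{4-hydroxy-3-[5-hydroxy-7-methoxy-2-(4-methoxyphenyl)-4-oxo-4H-chromen-8-yl]phenyl}-7-methoxy-2,3-dihydro-4H-chromen-4-one | COc1ccc(-c2cc(=O)c3c(O)cc(OC)c(-c4cc([C@@H]5CC(=O)c6c(O)cc(OC)cc6O5)ccc4O)c3o2)cc1 | target

**Step count and risks**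

Total step count: 9. Longest linear sequence: 7 steps (steps 1, 2, 3, 4, 5, 8, 9, from compound 1); the aryne precursor is a two-step side branch (steps 6 and 7).

Steps most likely to fail:

1. Step 8 (Proposed new method). Fluoride may not open the lactone at the acyl carbon fast enough, so the aryne would be lost to self-reaction. The ring-opened alkoxide may dehydrate by E1cB. The Boc carbonate may be cleaved or transferred, releasing a phenoxide that is arylated. The basic fluoride may also open the product flavanone by retro-oxa-Michael reaction and erode the configuration at C2. The fallback uses known chemistry and no aryne, and sets out from aldehyde 6. The cycloaddition of step 5, run with the pseudoenantiomeric O-trimethylsilylquinine, should give the mirror-image lactone tert-butyl {2-[5,7-dimethoxy-2-(4-methoxyphenyl)-4-oxo-4H-chromen-8-yl]-4-[(2R)-4-oxooxetan-2-yl]phenyl} carbonate F1. Caesium 3,5-dimethoxyphenoxide (from phenol 8 and Cs2CO3, DMF, rt) should open F1 at the benzylic carbon by SN2 alkyl–oxygen cleavage with inversion, giving (3S)-3-{4-[(tert-butoxycarbonyl)oxy]-3-[5,7-dimethoxy-2-(4-methoxyphenyl)-4-oxo-4H-chromen-8-yl]phenyl}-3-(3,5-dimethoxyphenoxy)propanoic acid F2. Intramolecular Friedel–Crafts acylation of the activated phenoxy ring through the mixed anhydride (trifluoroacetic anhydride, CH2Cl2, 0 °C) should then close ring C ortho to the ether oxygen and come back to the route at 17.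

2. Step 5. Unsubstituted ketene and a hindered aromatic aldehyde may give low conversion or poor facial selectivity, and ketene dimerisation may outrun the cycloaddition. The fallback sets the stereocentre by reduction and sets out from 6. Roskamp homologation with benzyl diazoacetate (SnCl2 cat., CH2Cl2, rt) should give the β-keto ester benzyl 3-{4-[(tert-butoxycarbonyl)oxy]-3-[5,7-dimethoxy-2-(4-methoxyphenyl)-4-oxo-4H-chromen-8-yl]phenyl}-3-oxopropanoate F3. Noyori asymmetric transfer hydrogenation (RuCl[(S,S)-TsDPEN](p-cymene), HCO2H/Et3N, rt), with the facial sense known for aryl ketones, should give the (3S)-hydroxy ester benzyl (3S)-3-{4-[(tert-butoxycarbonyl)oxy]-3-[5,7-dimethoxy-2-(4-methoxyphenyl)-4-oxo-4H-chromen-8-yl]phenyl}-3-hydroxypropanoate F4. Hydrogenolysis (H2, Pd/C, EtOAc) should give the acid (3S)-3-{4-[(tert-butoxycarbonyl)oxy]-3-[5,7-dimethoxy-2-(4-methoxyphenyl)-4-oxo-4H-chromen-8-yl]phenyl}-3-hydroxypropanoic acid F5. Lactonisation with retention through carboxyl activation (PhSO2Cl, pyridine, 0 °C) comes back to the route at 7.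

3. Step 3. Protodeboronation of the hindered, electron-rich boronate 3 in aqueous base may be faster than transmetalation at the tri-ortho-substituted centre. The fallback puts boron on the less hindered ring, protects first and couples without water; it sets out from 4 and 2. Boc2O/DMAP should give tert-butyl (4-formyl-2-iodophenyl) carbonate F6. Miyaura borylation (B2pin2, PdCl2(dppf), KOAc, 1,4-dioxane, 80 °C) should give tert-butyl [4-formyl-2-(4,4,5,5-tetramethyl-1,3,2-dioxaborolan-2-yl)phenyl] carbonate F7. Anhydrous Suzuki–Miyaura coupling of F7 with iodide 2 (Pd(OAc)2, SPhos, CsF, 1,4-dioxane, 80 °C) should give 6 directly, bypassing steps 2 to 4 and coming back to the route at 6.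

**Further compounds**

F1 | step 8 | tert-butyl {2-[5,7-dimethoxy-2-(4-methoxyphenyl)-4-oxo-4H-chromen-8-yl]-4-[(2R)-4-oxooxetan-2-yl]phenyl} carbonate | COc1ccc(-c2cc(=O)c3c(OC)cc(OC)c(-c4cc([C@H]5CC(=O)O5)ccc4OC(=O)OC(C)(C)C)c3o2)cc1
F2 | step 8 | (3S)-3-{4-[(tert-butoxycarbonyl)oxy]-3-[5,7-dimethoxy-2-(4-methoxyphenyl)-4-oxo-4H-chromen-8-yl]phenyl}-3-(3,5-dimethoxyphenoxy)propanoic acid | COc1ccc(-c2cc(=O)c3c(OC)cc(OC)c(-c4cc([C@@H](Oc5cc(OC)cc(OC)c5)CC(=O)O)ccc4OC(=O)OC(C)(C)C)c3o2)cc1
F3 | step 5 | benzyl 3-{4-[(tert-butoxycarbonyl)oxy]-3-[5,7-dimethoxy-2-(4-methoxyphenyl)-4-oxo-4H-chromen-8-yl]phenyl}-3-oxopropanoate | COc1ccc(-c2cc(=O)c3c(OC)cc(OC)c(-c4cc(C(=O)CC(=O)OCc5ccccc5)ccc4OC(=O)OC(C)(C)C)c3o2)cc1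
F4 | step 5 | benzyl (3S)-3-{4-[(tert-butoxycarbonyl)oxy]-3-[5,7-dimethoxy-2-(4-methoxyphenyl)-4-oxo-4H-chromen-8-yl]phenyl}-3-hydroxypropanoate | COc1ccc(-c2cc(=O)c3c(OC)cc(OC)c(-c4cc([C@@H](O)CC(=O)OCc5ccccc5)ccc4OC(=O)OC(C)(C)C)c3o2)cc1
F5 | step 5 | (3S)-3-{4-[(tert-butoxycarbonyl)oxy]-3-[5,7-dimethoxy-2-(4-methoxyphenyl)-4-oxo-4H-chromen-8-yl]phenyl}-3-hydroxypropanoic acid | COc1ccc(-c2cc(=O)c3c(OC)cc(OC)c(-c4cc([C@@H](O)CC(=O)O)ccc4OC(=O)OC(C)(C)C)c3o2)cc1
F6 | step 3 | tert-butyl (4-formyl-2-iodophenyl) carbonate | O=Cc1ccc(OC(=O)OC(C)(C)C)c(I)c1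
F7 | step 3 | tert-butyl [4-formyl-2-(4,4,5,5-tetramethyl-1,3,2-dioxaborolan-2-yl)phenyl] carbonate | O=Cc1ccc(OC(=O)OC(C)(C)C)c(B2OC(C)(C)C(C)(C)O2)c1
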